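Retrosynthesis: the phenol MOM ether, the C7 methyl ether and the C5 (E)-propenyl group are traced back to a C7 silyl group and a C5 carbinol; ring A is then cut at C3a–C7a, C4–C5 and C6–C7, and the resulting diyne at its O–C(sp) and C(sp)–Si bonds and at C2–C3.
Enabling feature (benzofuran numbering): ring A shares the C3a–C7a bond with the oxygen ring, so the chain O1–C2–C3 is a three-atom tether between an ynol ether (C7a≡C7) and a terminal alkyne (C3a≡C4), and C5 and C6 can be supplied by a third alkyne.
Forward order: the C2–C3 bond of the open chain is made first, the silylated alkynyl ether is built on the C2 oxygen, and ring A and the dihydrofuran ring then close together in one ruthenium-catalysed (2+2+2) cycloaddition; conversion of C7–Si into C7–OMe, dehydration and deprotection finish the synthesis.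
Stereochemistry: C3 comes from (R)-4-(trimethylsilyl)but-3-yn-2-ol by chirality transfer through an allenylzinc reagent, C2 from its anti-selective addition to the aldehyde; both centres lie in the tether and are not touched again, and the alkene forms (E) under thermodynamic control.

Key step: step 7

Remark on the chemistry: pent-1-yn-3-ol is used as the racemate, so the cycloadduct and the three compounds after it are mixtures of epimers at the side-chain carbinol carbon; this centre is left undefined in the SMILES and disappears on dehydration.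

Step 1
Reactants: 1 syringaldehyde (4-hydroxy-3,5-dimethoxybenzaldehyde)
Product: 2 3,5-dimethoxy-4-(methoxymethoxy)benzaldehyde
Conditions: MOMCl, i-Pr2NEt, CH2Cl2, 0 °C → rt
Reagents that add atoms: chloromethyl methyl ether, COCCl
Why: Base-mediated O-alkylation of the acidic 4-hydroxyl group (Williamson-type ether formation) gives a methoxymethyl acetal that survives the hydride, organolithium, fluoride and carbonate steps and falls to acid at the end.

Step 2
Reactants: 3 (R)-4-(trimethylsilyl)but-3-yn-2-ol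
Product: 4 (2R)-4-(trimethylsilyl)but-3-yn-2-yl methanesulfonate
Conditions: MsCl, Et3N, CH2Cl2, −78 → 0 °C
Reagents that add atoms: methanesulfonyl chloride, CS(=O)(=O)Cl
Why: Sulfonylation on oxygen (mesylation) does not touch the carbinol centre and turns the hydroxyl group into the leaving group needed for SN2′ displacement by palladium.

Step 3
Reactants: 2 3,5-dimethoxy-4-(methoxymethoxy)benzaldehyde; 4 (2R)-4-(trimethylsilyl)but-3-yn-2-yl methanesulfonate
Product: 6 (1S,2S)-1-[3,5-dimethoxy-4-(methoxymethoxy)phenyl]-2-methyl-4-(trimethylsilyl)but-3-yn-1-ol, via allenylzinc mesylate 5 (not isolated)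
Conditions: Pd(OAc)2 (5 mol%), PPh3 (5 mol%), Et2Zn (3 equiv), THF, −78 → −20 °C
Reagents that add atoms: none
Why: In this Marshall propargylation zerovalent palladium generated in situ displaces the mesylate anti (SN2′), transmetalation with Et2Zn gives allenylzinc 5, and its addition to aldehyde 2 through a closed six-membered transition state (syn SE2′) transfers the (R)-carbinol chirality to the methyl-bearing carbon (S, the later C3) and sets the new carbinol carbon (S, the later C2) anti to it.

Step 4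
Reactants: 6 (1S,2S)-1-[3,5-dimethoxy-4-(methoxymethoxy)phenyl]-2-methyl-4-(trimethylsilyl)but-3-yn-1-ol
Product: 8 (1S,2S)-1-[3,5-dimethoxy-4-(methoxymethoxy)phenyl]-2-methyl-4-(trimethylsilyl)but-3-yn-1-yl (E)-1,2-dichlorovinyl ether, via potassium alkoxide 7 (not isolated)
Conditions: KH, THF, 0 °C; then Cl2C=CHCl, −50 °C → rt
Reagents that add atoms: trichloroethylene, ClC=C(Cl)Cl
Why: The potassium alkoxide dehydrochlorinates trichloroethylene and adds to the dichloroethyne so formed (addition–elimination route to 1,2-dichlorovinyl ethers), a reaction at oxygen that leaves both stereocentres untouched.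

Step 5
Reactants: 8 (1S,2S)-1-[3,5-dimethoxy-4-(methoxymethoxy)phenyl]-2-methyl-4-(trimethylsilyl)but-3-yn-1-yl (E)-1,2-dichlorovinyl ether
Product: 12 (1S,2S)-1-[3,5-dimethoxy-4-(methoxymethoxy)phenyl]-2-methylbut-3-yn-1-yl ethynyl ether, via chloroethynyl ether 9 (not isolated), via lithium alkoxyacetylide 10 (not isolated), via C-silylated ethynyl ether 11 (not isolated)
Conditions: n-BuLi (2.3 equiv), THF, −78 → −40 °C; then MeOH, K2CO3, 0 °C → rt
Reagents that add atoms: none
Why: Dehydrochlorination and chlorine–lithium exchange turn the dichlorovinyl ether into the lithium alkoxyacetylide (dichlorovinyl ether route to ynol ethers), which methanol protonates before base-catalysed methanolysis strips the C-trimethylsilyl group, so that the carbon alkyne is freed while no second, more labile alkynylsilane is present.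

Step 6
Reactants: 12 (1S,2S)-1-[3,5-dimethoxy-4-(methoxymethoxy)phenyl]-2-methylbut-3-yn-1-yl ethynyl ether
Product: 14 (1S,2S)-1-[3,5-dimethoxy-4-(methoxymethoxy)phenyl]-2-methylbut-3-yn-1-yl [benzyl(dimethyl)silyl]ethynyl ether, via lithium alkoxyacetylide 13 (not isolated)
Conditions: LiN(SiMe3)2 (1.0 equiv), THF, −78 °C; then BnMe2SiCl, −78 → 0 °C
Reagents that add atoms: benzyl(chloro)dimethylsilane, C[Si](C)(Cl)Cc1ccccc1
Why: Under equilibrating conditions LiN(SiMe3)2 should metalate only the alkoxyethyne C–H bond, which the inductive pull of the oxygen makes the more acidic of the two alkyne C–H bonds (much as phenylethyne is more acidic than an alkylethyne), and the acetylide is then silylated by the chlorosilane (acetylide C-silylation).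

Step 7
Reactants: 14 (1S,2S)-1-[3,5-dimethoxy-4-(methoxymethoxy)phenyl]-2-methylbut-3-yn-1-yl [benzyl(dimethyl)silyl]ethynyl ether; 15 pent-1-yn-3-ol (racemic)
Product: 16 1-{(2S,3S)-7-[benzyl(dimethyl)silyl]-2-[3,5-dimethoxy-4-(methoxymethoxy)phenyl]-3-methyl-2,3-dihydro-1-benzofuran-5-yl}propan-1-ol
Conditions: Cp*RuCl(cod) (5 mol%), 15 (3 equiv), ClCH2CH2Cl, rt, 14 added slowly
Reagents that add atoms: none
Why: Proposed new method: the Cp*RuCl fragment (divalent ruthenium, freed from cod) should bind both alkynes of 14 and couple them oxidatively to a ruthenacyclopentadiene, creating C3a–C7a and thereby closing the oxygen ring as a five-membered ring across the O1–C2–C3 tether; coordination and insertion of 15 followed by reductive elimination then make C4–C5 and C6–C7 and close ring A as the new benzene ring in the same catalytic cycle. The closest known reaction type is the Cp*RuCl(cod)- or RhCl(PPh3)3-catalysed (2+2+2) cycloaddition of 1,6-diynes with terminal alkynes, together with the cyclotrimerisation of ynamide-tethered diynes to indolines; a 1,6-diyne whose tether ends in a silylated ynol ether has not been used. No stereocentre is formed, since C2 and C3 lie in the tether and take no part, and the carbinol centre is brought in by racemic 15. The step needs regioselective insertion that puts the side chain on C5 and not on C6: the silyl group shields the ruthenium–carbon bond at C7, so 15 should add at the unsubstituted C4 terminus and turn its substituent away from silicon, which is the meta selectivity known for 1,6-diynes with one substituted terminus. Cross-cycloaddition instead of diyne dimerisation is favoured by adding 14 slowly to an excess of 15, and the reaction at room temperature keeps the benzylic alkynyl ether below the temperature of its sigmatropic rearrangement.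

Step 8
Reactants: 16 1-{(2S,3S)-7-[benzyl(dimethyl)silyl]-2-[3,5-dimethoxy-4-(methoxymethoxy)phenyl]-3-methyl-2,3-dihydro-1-benzofuran-5-yl}propan-1-ol
Product: 18 (2S,3S)-2-[3,5-dimethoxy-4-(methoxymethoxy)phenyl]-5-(1-hydroxypropyl)-3-methyl-2,3-dihydro-1-benzofuran-7-ol, via arylsilanol 17 (not isolated)
Conditions: Bu4NF, THF, 0 °C → rt; then KHCO3, H2O2 (30% aq), MeOH, rt → 40 °C
Reagents that add atoms: hydrogen peroxide, OO
Why: Fluoride cleaves the benzyl–silicon bond to give silanol 17, whose peroxide adduct rearranges by 1,2-shift of the aryl group from silicon to oxygen with retention of the ring position (Tamao–Fleming oxidation), the MOM acetal and the free alcohol being inert to basic peroxide.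

Step 9
Reactants: 18 (2S,3S)-2-[3,5-dimethoxy-4-(methoxymethoxy)phenyl]-5-(1-hydroxypropyl)-3-methyl-2,3-dihydro-1-benzofuran-7-ol
Product: 19 1-{(2S,3S)-2-[3,5-dimethoxy-4-(methoxymethoxy)phenyl]-7-methoxy-3-methyl-2,3-dihydro-1-benzofuran-5-yl}propan-1-ol
Conditions: MeI, K2CO3, acetone, 50 °C
Reagents that add atoms: iodomethane, CI
Why: Carbonate deprotonates only the phenol, and the phenoxide is methylated by SN2 reaction with iodomethane (Williamson ether synthesis) while the secondary alcohol stays free.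

Step 10
Reactants: 19 1-{(2S,3S)-2-[3,5-dimethoxy-4-(methoxymethoxy)phenyl]-7-methoxy-3-methyl-2,3-dihydro-1-benzofuran-5-yl}propan-1-ol
Product: 20 (2S,3S)-2-[3,5-dimethoxy-4-(methoxymethoxy)phenyl]-7-methoxy-3-methyl-5-[(E)-prop-1-en-1-yl]-2,3-dihydro-1-benzofuran
Conditions: p-TsOH·H2O (5 mol%), toluene, 60 °C
Reagents that add atoms: none
Why: Acid-catalysed E1 dehydration passes through the benzylic cation stabilised by the para ring oxygen O1 and gives the conjugated (E)-propenyl group under thermodynamic control, the aryl MOM acetal having no nucleophile for its cleavage in dry toluene.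

Step 11
Reactants: 20 (2S,3S)-2-[3,5-dimethoxy-4-(methoxymethoxy)phenyl]-7-methoxy-3-methyl-5-[(E)-prop-1-en-1-yl]-2,3-dihydro-1-benzofuran
Product: 21 odoratisol A, 2,6-dimethoxy-4-{(2S,3S)-7-methoxy-3-methyl-5-[(E)-prop-1-en-1-yl]-2,3-dihydro-1-benzofuran-2-yl}phenol
Conditions: HCl (cat.), MeOH, rt
Reagents that add atoms: none
Why: Acid-catalysed acetal exchange with methanol (MOM cleavage) frees the phenol, C3 cannot epimerise, and any reversible opening at the benzylic C2–O1 bond recloses to the more stable trans ring.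

Compound list
1 | syringaldehyde (4-hydroxy-3,5-dimethoxybenzaldehyde) | COc1cc(C=O)cc(OC)c1O | starting material
2 | 3,5-dimethoxy-4-(methoxymethoxy)benzaldehyde | COCOc1c(OC)cc(C=O)cc1OC | intermediate
3 | (R)-4-(trimethylsilyl)but-3-yn-2-ol | C[C@@H](O)C#C[Si](C)(C)C | starting material
4 | (2R)-4-(trimethylsilyl)but-3-yn-2-yl methanesulfonate | C[C@@H](OS(C)(=O)=O)C#C[Si](C)(C)C | intermediate
5 | (aS)-[1-(trimethylsilyl)buta-1,2-dien-1-yl]zinc methanesulfonate | CC([H])=[C@]=C([Zn]OS(C)(=O)=O)[Si](C)(C)C | intermediate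
6 | (1S,2S)-1-[3,5-dimethoxy-4-(methoxymethoxy)phenyl]-2-methyl-4-(trimethylsilyl)but-3-yn-1-ol | C[Si](C)(C)C#C[C@H](C)[C@@H](c1cc(OC)c(OCOC)c(OC)c1)O | intermediate
7 | potassium (1S,2S)-1-[3,5-dimethoxy-4-(methoxymethoxy)phenyl]-2-methyl-4-(trimethylsilyl)but-3-yn-1-olate | C[Si](C)(C)C#C[C@H](C)[C@@H](c1cc(OC)c(OCOC)c(OC)c1)[O-].[K+] | intermediate
8 | (1S,2S)-1-[3,5-dimethoxy-4-(methoxymethoxy)phenyl]-2-methyl-4-(trimethylsilyl)but-3-yn-1-yl (E)-1,2-dichlorovinyl ether | C[Si](C)(C)C#C[C@H](C)[C@@H](c1cc(OC)c(OCOC)c(OC)c1)O/C(Cl)=C\Cl | intermediate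
9 | (1S,2S)-1-[3,5-dimethoxy-4-(methoxymethoxy)phenyl]-2-methyl-4-(trimethylsilyl)but-3-yn-1-yl chloroethynyl ether | C[Si](C)(C)C#C[C@H](C)[C@@H](c1cc(OC)c(OCOC)c(OC)c1)OC#CCl | intermediate
10 | [2-({(1S,2S)-1-[3,5-dimethoxy-4-(methoxymethoxy)phenyl]-2-methyl-4-(trimethylsilyl)but-3-yn-1-yl}oxy)ethynyl]lithium | C[Si](C)(C)C#C[C@H](C)[C@@H](c1cc(OC)c(OCOC)c(OC)c1)OC#C[Li] | intermediate
11 | (1S,2S)-1-[3,5-dimethoxy-4-(methoxymethoxy)phenyl]-2-methyl-4-(trimethylsilyl)but-3-yn-1-yl ethynyl ether | C[Si](C)(C)C#C[C@H](C)[C@@H](c1cc(OC)c(OCOC)c(OC)c1)OC#C | intermediate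
12 | (1S,2S)-1-[3,5-dimethoxy-4-(methoxymethoxy)phenyl]-2-methylbut-3-yn-1-yl ethynyl ether | C#C[C@H](C)[C@@H](c1cc(OC)c(OCOC)c(OC)c1)OC#C | intermediate
13 | [2-({(1S,2S)-1-[3,5-dimethoxy-4-(methoxymethoxy)phenyl]-2-methylbut-3-yn-1-yl}oxy)ethynyl]lithium | C#C[C@H](C)[C@@H](c1cc(OC)c(OCOC)c(OC)c1)OC#C[Li] | intermediate
14 | (1S,2S)-1-[3,5-dimethoxy-4-(methoxymethoxy)phenyl]-2-methylbut-3-yn-1-yl [benzyl(dimethyl)silyl]ethynyl ether | C#C[C@H](C)[C@@H](c1cc(OC)c(OCOC)c(OC)c1)OC#C[Si](C)(C)Cc1ccccc1 | intermediate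
15 | pent-1-yn-3-ol (racemic) | CCC(O)C#C | starting material
16 | 1-{(2S,3S)-7-[benzyl(dimethyl)silyl]-2-[3,5-dimethoxy-4-(methoxymethoxy)phenyl]-3-methyl-2,3-dihydro-1-benzofuran-5-yl}propan-1-ol | CCC(O)c1cc([Si](C)(C)Cc3ccccc3)c2c(c1)[C@H](C)[C@@H](c1cc(OC)c(OCOC)c(OC)c1)O2 | intermediate
17 | 1-{(2S,3S)-2-[3,5-dimethoxy-4-(methoxymethoxy)phenyl]-7-[hydroxy(dimethyl)silyl]-3-methyl-2,3-dihydro-1-benzofuran-5-yl}propan-1-ol | CCC(O)c1cc([Si](C)(C)O)c2c(c1)[C@H](C)[C@@H](c1cc(OC)c(OCOC)c(OC)c1)O2 | intermediate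
18 | (2S,3S)-2-[3,5-dimethoxy-4-(methoxymethoxy)phenyl]-5-(1-hydroxypropyl)-3-methyl-2,3-dihydro-1-benzofuran-7-ol | CCC(O)c1cc(O)c2c(c1)[C@H](C)[C@@H](c1cc(OC)c(OCOC)c(OC)c1)O2 | intermediate
19 | 1-{(2S,3S)-2-[3,5-dimethoxy-4-(methoxymethoxy)phenyl]-7-methoxy-3-methyl-2,3-dihydro-1-benzofuran-5-yl}propan-1-ol | CCC(O)c1cc(OC)c2c(c1)[C@H](C)[C@@H](c1cc(OC)c(OCOC)c(OC)c1)O2 | intermediate
20 | (2S,3S)-2-[3,5-dimethoxy-4-(methoxymethoxy)phenyl]-7-methoxy-3-methyl-5-[(E)-prop-1-en-1-yl]-2,3-dihydro-1-benzofuran | C/C=C/c1cc(OC)c2c(c1)[C@H](C)[C@@H](c1cc(OC)c(OCOC)c(OC)c1)O2 | intermediate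
21 | odoratisol A, 2,6-dimethoxy-4-{(2S,3S)-7-methoxy-3-methyl-5-[(E)-prop-1-en-1-yl]-2,3-dihydro-1-benzofuran-2-yl}phenol | C/C=C/c1cc(OC)c2c(c1)[C@H](C)[C@@H](c1cc(OC)c(O)c(OC)c1)O2 | target

Total step count: 11
Longest linear sequence: 10 steps (1 → 2 → 6 → 8 → 12 → 14 → 16 → 18 → 19 → 20 → 21; the branch 3 → 4 joins in step 3 and is equally long)

Steps most likely to fail

Step 7 (the step that goes beyond known chemistry). What may go wrong: oxidative coupling of the silylated alkynyl ether with the terminal alkyne may be too slow, so that the diyne dimerises or the monoalkyne trimerises, or the monoalkyne may insert in the reverse orientation and put the side chain on C6. Fallback (known chemistry; ring A is brought in preformed and the oxygen ring is closed last): it sets out from 2. An Evans syn-aldol reaction of 2 with the dibutylboron enolate of (S)-4-benzyl-3-{[5-bromo-3-methoxy-2-(methoxymethoxy)phenyl]acetyl}-1,3-oxazolidin-2-one F1 (made from the arylacetyl chloride and the lithiated auxiliary; Bu2BOTf, i-Pr2NEt, CH2Cl2, −78 → 0 °C) should give the (2S,3S)-aldol adduct F2. LiBH4 removes the auxiliary to give the 1,3-diol F3, whose primary hydroxyl group is converted into the primary tosylate F4 (TsCl, pyridine) and reduced with LiEt3BH to the (1S,2S)-1,2-diarylpropan-1-ol F5. HCl in methanol then cleaves both MOM groups and closes the dihydrofuran ring through the benzylic cation to the trans-5-bromodihydrobenzofuran phenol F6; C3 is fixed by the aldol step and C2 settles trans. Suzuki–Miyaura coupling of F6 with potassium (E)-prop-1-enyltrifluoroborate (PdCl2(dppf), Cs2CO3, THF/H2O) comes back to the route at 21.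

Step 6. What may go wrong: metalation may fail to discriminate between the two alkyne C–H bonds, so that silicon is delivered to the carbon alkyne or to both termini. Fallback (steric differentiation of two alkynylsilanes in place of acidity-based metalation): it sets out from 10, the lithium acetylide formed in step 5. Trapping 10 with chlorodiisopropylsilane (−78 → 0 °C) gives the doubly silylated diyne F7. K2CO3 in methanol at 0 °C then removes only the unhindered C-trimethylsilyl group and gives the (diisopropylsilyl)ethynyl ether F8, the hindered silyl group resisting methanolysis as triisopropylsilylalkynes do. Cycloaddition of F8 with 15 under the conditions of step 7 gives the arylhydrosilane F9, and Tamao–Fleming oxidation (KF, KHCO3, H2O2, THF/MeOH, 50 °C) comes back to the route at 18.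

Step 5. What may go wrong: the unsubstituted alkynyl ether may be lost during methanolysis and isolation through ionisation of the benzylic C–O bond, hydration or sigmatropic rearrangement. Fallback (the carbon alkyne is freed before the alkynyl ether exists): it sets out from 8. K2CO3 in methanol removes the trimethylsilyl group at the stage of the robust dichlorovinyl ether and gives the terminal-alkyne dichlorovinyl ether F10. n-BuLi (3.2 equiv, THF, −78 → −40 °C) then deprotonates the alkyne and converts the dichlorovinyl ether into the dilithium bis(acetylide) F11, which is protonated with methanol at −78 °C and comes back to the route at 12, taken on cold and without chromatography.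

Further compounds
F1 | step 7 | (S)-4-benzyl-3-{[5-bromo-3-methoxy-2-(methoxymethoxy)phenyl]acetyl}-1,3-oxazolidin-2-one | O=C(Cc1cc(Br)cc(OC)c1OCOC)N1[C@@H](Cc2ccccc2)COC1=O
F2 | step 7 | (S)-4-benzyl-3-{(2S,3S)-2-[5-bromo-3-methoxy-2-(methoxymethoxy)phenyl]-3-[3,5-dimethoxy-4-(methoxymethoxy)phenyl]-3-hydroxypropanoyl}-1,3-oxazolidin-2-one | O=C(N1[C@@H](Cc2ccccc2)COC1=O)[C@@H](c1cc(Br)cc(OC)c1OCOC)[C@H](O)c1cc(OC)c(OCOC)c(OC)c1
F3 | step 7 | (1S,2R)-2-[5-bromo-3-methoxy-2-(methoxymethoxy)phenyl]-1-[3,5-dimethoxy-4-(methoxymethoxy)phenyl]propane-1,3-diol | OC[C@@H](c1cc(Br)cc(OC)c1OCOC)[C@H](O)c1cc(OC)c(OCOC)c(OC)c1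
F4 | step 7 | (2R,3S)-2-[5-bromo-3-methoxy-2-(methoxymethoxy)phenyl]-3-[3,5-dimethoxy-4-(methoxymethoxy)phenyl]-3-hydroxypropyl 4-methylbenzenesulfonate | Cc1ccc(cc1)S(=O)(=O)OC[C@@H](c1cc(Br)cc(OC)c1OCOC)[C@H](O)c1cc(OC)c(OCOC)c(OC)c1
F5 | step 7 | (1S,2S)-2-[5-bromo-3-methoxy-2-(methoxymethoxy)phenyl]-1-[3,5-dimethoxy-4-(methoxymethoxy)phenyl]propan-1-ol | C[C@@H](c1cc(Br)cc(OC)c1OCOC)[C@H](O)c1cc(OC)c(OCOC)c(OC)c1
F6 | step 7 | 4-[(2S,3S)-5-bromo-7-methoxy-3-methyl-2,3-dihydro-1-benzofuran-2-yl]-2,6-dimethoxyphenol | Brc1cc(OC)c2c(c1)[C@H](C)[C@@H](c1cc(OC)c(O)c(OC)c1)O2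
F7 | step 6 | (1S,2S)-1-[3,5-dimethoxy-4-(methoxymethoxy)phenyl]-2-methyl-4-(trimethylsilyl)but-3-yn-1-yl (diisopropylsilyl)ethynyl ether | C[Si](C)(C)C#C[C@H](C)[C@@H](c1cc(OC)c(OCOC)c(OC)c1)OC#C[SiH](C(C)C)C(C)C
F8 | step 6 | (1S,2S)-1-[3,5-dimethoxy-4-(methoxymethoxy)phenyl]-2-methylbut-3-yn-1-yl (diisopropylsilyl)ethynyl ether | C#C[C@H](C)[C@@H](c1cc(OC)c(OCOC)c(OC)c1)OC#C[SiH](C(C)C)C(C)C
F9 | step 6 | 1-{(2S,3S)-7-(diisopropylsilyl)-2-[3,5-dimethoxy-4-(methoxymethoxy)phenyl]-3-methyl-2,3-dihydro-1-benzofuran-5-yl}propan-1-ol | CCC(O)c1cc([SiH](C(C)C)C(C)C)c2c(c1)[C@H](C)[C@@H](c1cc(OC)c(OCOC)c(OC)c1)O2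
F10 | step 5 | (1S,2S)-1-[3,5-dimethoxy-4-(methoxymethoxy)phenyl]-2-methylbut-3-yn-1-yl (E)-1,2-dichlorovinyl ether | C#C[C@H](C)[C@@H](c1cc(OC)c(OCOC)c(OC)c1)O/C(Cl)=C\Cl
F11 | step 5 | dilithium bis(acetylide) of (1S,2S)-1-[3,5-dimethoxy-4-(methoxymethoxy)phenyl]-2-methylbut-3-yn-1-yl ethynyl ether | [Li]C#C[C@H](C)[C@@H](c1cc(OC)c(OCOC)c(OC)c1)OC#C[Li]
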